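**Assumption:** "Mutafran C" is taken to be mutafuran C and the SMILES is authoritative. It decodes to a 2,5-trans tetrahydrofuran, (R) at the carbon bearing the butanoate arm (C2) and (S) at the carbon bearing the alkyne (C5).

## Retrosynthetic overview

1. Last bond: Sonogashira C(sp)–C(sp2) coupling of tetrahydrofuranyl alkyne 12 with (1E,9E)-1-bromo-10-iododeca-1,9-diene 18 (C–I reacts, C–Br is kept).
2. Alkyne 12 comes from a C5–CH2OBn group (→ CHO → C≡CH); the butanoate arm comes from Wittig/hydrogenation of a THF–CH2CHO.
3. The only ring, the tetrahydrofuran, is closed once by an amine-catalysed intramolecular oxa-Michael addition of the C5 alcohol onto an enal (5-exo), setting C2 trans to C5.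
4. The hydroxy-enal comes from cross-metathesis of (S)-1-(benzyloxy)hex-5-en-2-ol, made from (S)-benzyl glycidyl ether and allyl Grignard.
5. Diene 18 comes from non-3-yn-1-ol: zipper, hydrozirconation/NBS, oxidation, Ohira–Bestmann, hydrozirconation/I2.

Reagents that deliver carbon are numbered as compounds; NBS and I2 appear only as reagents.

## Route

### Core fragment

**Step 1**
Reactants: 1, (S)-benzyl glycidyl ether; 2, allylmagnesium bromide
Product: 3, (S)-1-(benzyloxy)hex-5-en-2-ol
Conditions: allylMgBr (1.5 equiv), CuI (10 mol%), THF, −40 → 0 °C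
Reagents that add atoms: allylmagnesium bromide (2), C=CC[Mg]Br
Why: Copper-catalysed SN2 epoxide opening at the unhindered CH2; the chiral-pool stereocentre (future C5) is not touched.

**Step 2**
Reactants: 3; 4, crotonaldehyde
Product: 5, (S,E)-7-(benzyloxy)-6-hydroxyhept-2-enal
Conditions: crotonaldehyde (5 equiv), Hoveyda–Grubbs II (3 mol%), CH2Cl2, 40 °C
Reagents that add atoms: crotonaldehyde (4), C/C=C/C=O (delivers =CH–CHO; propene is lost)
Why: Olefin cross-metathesis of a terminal alkene with an electron-poor enal is E-selective and tolerates the free alcohol and benzyl ether.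

**Step 3 (ring closure)**
Reactants: 5
Product: 6, 2-[(2S,5S)-5-[(benzyloxy)methyl]oxolan-2-yl]acetaldehyde (2,5-trans)
Conditions: (R)-α,α-diphenylprolinol TMS ether (20 mol%), PhCO2H (20 mol%), CH2Cl2, −30 °C
Reagents that add atoms: none
Why: Iminium-activated intramolecular oxa-Michael addition (5-exo-trig) closes the tetrahydrofuran; the (R)-catalyst blocks one enal face, so the C6 oxygen adds to the other and sets the new centre trans to the existing one under catalyst control.

**Step 4**
Reactants: 6; 7, methyl (triphenylphosphoranylidene)acetate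
Product: 8, methyl (E)-4-[(2S,5S)-5-[(benzyloxy)methyl]oxolan-2-yl]but-2-enoate
Conditions: Ph3P=CHCO2Me (1.3 equiv), CH2Cl2, rt
Reagents that add atoms: ylide 7, COC(=O)C=P(c1ccccc1)(c1ccccc1)c1ccccc1 (delivers =CH–CO2Me)
Why: Stabilised-ylide Wittig olefination under neutral conditions, which avoids retro-oxa-Michael opening of the β-alkoxy aldehyde.

**Step 5**
Reactants: 8
Product: 9, methyl 4-[(2R,5S)-5-(hydroxymethyl)oxolan-2-yl]butanoate
Conditions: H2 (1 atm), 10% Pd/C, MeOH, rt
Reagents that add atoms: none
Why: Catalytic hydrogenation saturates the enoate and hydrogenolyses the benzyl ether in one operation; no stereocentre is touched (the C2 descriptor changes from S to R only through CIP priorities).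

**Step 6**
Reactants: 9
Product: 10, methyl 4-[(2R,5S)-5-formyloxolan-2-yl]butanoate
Conditions: Dess–Martin periodinane, NaHCO3, CH2Cl2, 0 °C → rt; used crude
Reagents that add atoms: none
Why: Dess–Martin oxidation is mild and non-basic, so the α-alkoxy aldehyde is formed without epimerising C5.

**Step 7**
Reactants: 10; 11, dimethyl (1-diazo-2-oxopropyl)phosphonate
Product: 12, methyl 4-[(2R,5S)-5-ethynyloxolan-2-yl]butanoate
Conditions: 11 (1.3 equiv), K2CO3, MeOH, 0 °C → rt
Reagents that add atoms: Ohira–Bestmann reagent (11), COP(=O)(OC)C(=[N+]=[N-])C(C)=O (delivers the terminal alkyne carbon)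
Why: Seyferth–Gilbert homologation in its Ohira–Bestmann form converts the aldehyde to the terminal alkyne; K2CO3/MeOH is degenerate for the methyl ester.

### Side-chain fragment

**Step 8**
Reactants: 13, non-3-yn-1-ol
Product: 14, non-8-yn-1-ol
Conditions: KH, H2N(CH2)3NH2 (KAPA), 0 °C → rt; aq. NH4Cl
Reagents that add atoms: none
Why: Alkyne zipper isomerisation, driven to the chain terminus by formation of the terminal acetylide.

**Step 9**
Reactants: 14
Product: 15, (E)-9-bromonon-8-en-1-ol
Conditions: Cp2Zr(H)Cl (2.2 equiv), THF, rt; then NBS (1.5 equiv), 0 °C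
Reagents that add atoms: N-bromosuccinimide, O=C1CCC(=O)N1Br
Why: Syn hydrozirconation puts Zr on the terminal carbon (the first equivalent is consumed as the Zr alkoxide) and bromination proceeds with retention, giving the E-vinyl bromide.

**Step 10**
Reactants: 15
Product: 16, (E)-9-bromonon-8-enal
Conditions: Dess–Martin periodinane, NaHCO3, CH2Cl2, rt
Reagents that add atoms: none
Why: Dess–Martin oxidation of the primary alcohol; the vinyl bromide is inert.

**Step 11**
Reactants: 16; 11
Product: 17, (E)-1-bromodec-1-en-9-yne
Conditions: 11 (1.3 equiv), K2CO3, MeOH, rt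
Reagents that add atoms: Ohira–Bestmann reagent (11), COP(=O)(OC)C(=[N+]=[N-])C(C)=O
Why: Ohira–Bestmann homologation of an unhindered aldehyde; carbonate in methanol does not affect the vinyl bromide.

**Step 12**
Reactants: 17
Product: 18, (1E,9E)-1-bromo-10-iododeca-1,9-diene
Conditions: Cp2Zr(H)Cl (1.1 equiv), THF, rt, 30 min; then I2, 0 °C
Reagents that add atoms: iodine, II
Why: Hydrozirconation–iodination; the terminal alkyne reacts far faster than the E-disubstituted bromoalkene, and syn addition with retentive iodination gives a geometrically pure E-vinyl iodide.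

### Coupling

**Step 13**
Reactants: 12; 18 (1.2 equiv)
Product: 19, mutafuran C, methyl 4-[(2R,5S)-5-[(3E,11E)-12-bromododeca-3,11-dien-1-yn-1-yl]oxolan-2-yl]butanoate
Conditions: Pd(PPh3)4 (5 mol%), CuI (10 mol%), i-Pr2NH, THF (degassed), rt
Reagents that add atoms: none (both partners are listed reactants; iodide is lost)
Why: Sonogashira coupling; oxidative addition into C–I is much faster than into C–Br at room temperature, and the alkene geometry is retained.

## Compound list

1 | (S)-benzyl glycidyl ether | C1[C@H](O1)COCc2ccccc2 | starting material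
2 | allylmagnesium bromide | C=CC[Mg]Br | starting material
3 | (S)-1-(benzyloxy)hex-5-en-2-ol | C=CCC[C@@H](COCc1ccccc1)O | intermediate
4 | crotonaldehyde | C/C=C/C=O | starting material
5 | (S,E)-7-(benzyloxy)-6-hydroxyhept-2-enal | O=C/C=C/CC[C@@H](COCc1ccccc1)O | intermediate
6 | 2-[(2S,5S)-5-[(benzyloxy)methyl]oxolan-2-yl]acetaldehyde | O=CC[C@@H]1CC[C@@H](COCc2ccccc2)O1 | intermediate
7 | methyl (triphenylphosphoranylidene)acetate | COC(=O)C=P(c1ccccc1)(c1ccccc1)c1ccccc1 | starting material
8 | methyl (E)-4-[(2S,5S)-5-[(benzyloxy)methyl]oxolan-2-yl]but-2-enoate | COC(=O)/C=C/C[C@@H]1CC[C@@H](COCc2ccccc2)O1 | intermediate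
9 | methyl 4-[(2R,5S)-5-(hydroxymethyl)oxolan-2-yl]butanoate | COC(=O)CCC[C@@H]1CC[C@@H](CO)O1 | intermediate
10 | methyl 4-[(2R,5S)-5-formyloxolan-2-yl]butanoate | COC(=O)CCC[C@@H]1CC[C@@H](C=O)O1 | intermediate
11 | dimethyl (1-diazo-2-oxopropyl)phosphonate | COP(=O)(OC)C(=[N+]=[N-])C(C)=O | starting material
12 | methyl 4-[(2R,5S)-5-ethynyloxolan-2-yl]butanoate | COC(=O)CCC[C@@H]1CC[C@@H](C#C)O1 | intermediate
13 | non-3-yn-1-ol | CCCCCC#CCCO | starting material
14 | non-8-yn-1-ol | C#CCCCCCCCO | intermediate
15 | (E)-9-bromonon-8-en-1-ol | OCCCCCCC/C=C/Br | intermediate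
16 | (E)-9-bromonon-8-enal | O=CCCCCCC/C=C/Br | intermediate
17 | (E)-1-bromodec-1-en-9-yne | C#CCCCCCC/C=C/Br | intermediate
18 | (1E,9E)-1-bromo-10-iododeca-1,9-diene | I/C=C/CCCCCC/C=C/Br | intermediate
19 | mutafuran C | COC(=O)CCC[C@@H]1CC[C@@H](C#C/C=C/CCCCCC/C=C/Br)O1 | target

## Totals

- Total step count: 13
- Longest linear sequence: 8 (steps 1–7, then 13); 8/13 ≈ 0.62. The side-chain branch is 5 steps plus the coupling.

## Three steps most likely to fail

1. **Step 3, trans selectivity of the oxa-Michael.** The catalyst may not fully control the new centre, and retro-Michael can erode the ratio. Fallback: keep the oxa-Michael closure but change acceptor and activation mode. Cross-metathesise 3 with 4-methoxyphenyl vinyl ketone and cyclise the ε-hydroxy enone with a cinchona-derived bifunctional aminothiourea, choosing the pseudo-enantiomer that gives trans. Then Baeyer–Villiger to the aryl ester and DIBAL-H to rejoin at aldehyde 6.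

2. **Steps 6–7, epimerisation of the α-alkoxy aldehyde at C5.** Fallback: carry the alkyne from the start so no C5 aldehyde is ever made. Prepare (S)-1-(triisopropylsilyl)hept-6-en-1-yn-3-ol by Noyori transfer hydrogenation of the ynone from pent-4-enoyl chloride and TIPS-acetylene. Run the same cross-metathesis, oxa-Michael and Wittig steps, reduce the enoate with a copper hydride conjugate reduction instead of H2/Pd, and remove TIPS with TBAF.

3. **Step 13, iodide versus bromide selectivity and alkyne homocoupling.** Fallback: install the bromide last. Couple 12 with (E)-9-iodonon-8-en-1-ol (from 14 by hydrozirconation/I2), oxidise the terminal alcohol to the aldehyde, and form the E-vinyl bromide by Takai olefination (CHBr3, CrBr2).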